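## Retrosynthetic overview

1. Target ⇒ 8-O-acyl bond (hindered 8-alcohol plus (2R,3R)-epoxyangelic acid, itself from Sharpless epoxidation of angelyl alcohol), 14-acetate and 1,10-oxirane (hydroxyl-directed Sharpless epoxidation) ⇒ an 8,14-dihydroxy heliangolide triene.
2. Ten-membered ring ⇒ C7–C8: a samarium ketyl at C8 (the aldehyde is masked as a lactol with the C14 hydroxyl) adds to the β-carbon C7 of a C6 butenolide, closing the ring and setting C7 and C8 in one step; the α-methylene is added afterwards.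
3. Butenolide ⇒ catalytic asymmetric propiolate addition to a neral-type Z-enal (sets C6), then Lindlar reduction and lactonisation.
4. Acyclic chain ⇒ Z-selective Still–Gennari olefination (C1=C10) of the C1 aldehyde from ozonolysis of neryl acetate (C4=C5 Z comes from nerol) with a phosphonate carrying C8 as a dimethyl acetal.
5. Ring order: temporary oxolane acetal → butenolide → ten-membered carbocycle → ring oxirane; the side-chain oxirane is made separately and attached last.

## Assumptions and notation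

- Locants follow germacrane numbering: C6 lactone O–CH, C7 ring fusion, C8 ester carbinol, C1/C10 oxirane carbons, C14 the CH2O on C10, C15 the methyl on C4, C11=C13 the methylene, C12 the lactone carbonyl. "1(10)Z" is the CIP descriptor of the ring-trans olefin (C2 cis to C14).
- The oxolane acetal carbon (future C8) in 10, 11 and 13–16 is an inconsequential epimer mixture, erased in step 9, and is left undefined in the SMILES.
- (S,S)-ProPhenol is assumed to be the ligand enantiomer that gives the (4R)-carbinol 13; if the sense is opposite, (R,R)-ProPhenol is used.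
- Angelic acid, neryl acetate, methyl bis(2,2,2-trifluoroethyl)phosphonoacetate, 2,2-dimethoxyethanol and methyl propiolate are taken as commercial.

## Route

Step 1
Reactants: 1 neryl acetate
Product: 3 (2Z)-3-methyl-6-oxohex-2-en-1-yl acetate, via ozonide 2 (not isolated)
Conditions: O3 (1.0 equiv), CH2Cl2, −78 °C; then Me2S, −78 °C to rt
Reagents that add atoms: ozone, [O-][O+]=O
Why: Criegee ozonolysis is fastest at the electron-rich isopropylidene olefin because the other trisubstituted olefin is deactivated by its allylic acetate, so the Z-C4=C5 unit of nerol is kept intact.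

Step 2
Reactants: 4 methyl 2-[bis(2,2,2-trifluoroethoxy)phosphoryl]acetate; 5 2,2-dimethoxyethanol
Product: 7 methyl 2-[bis(2,2,2-trifluoroethoxy)phosphoryl]-4,4-dimethoxybutanoate, via 2,2-dimethoxyethyl triflate 6 (not isolated)
Conditions: 5, Tf2O, 2,6-lutidine, CH2Cl2, −78 °C; then added to 4 + NaH, THF, −20 °C to rt
Reagents that add atoms: none
Why: Triflate formation followed by SN2 alkylation of the soft sodium phosphonoacetate anion; the primary triflate reacts at low temperature where the corresponding bromo acetal is sluggish.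

Step 3
Reactants: 3 (2Z)-3-methyl-6-oxohex-2-en-1-yl acetate; 7 methyl 2-[bis(2,2,2-trifluoroethoxy)phosphoryl]-4,4-dimethoxybutanoate
Product: 8 methyl (2Z,6Z)-8-acetoxy-2-(2,2-dimethoxyethyl)-6-methylocta-2,6-dienoate
Conditions: 7, KN(SiMe3)2, 18-crown-6, THF, −78 °C; then 3
Reagents that add atoms: none
Why: Still–Gennari variant of the Horner–Wadsworth–Emmons olefination; the electron-poor trifluoroethyl phosphonate with a dissociated potassium ion eliminates under kinetic control to the Z-enoate (C2 cis to the ester carbon that becomes C14, C9 trans).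

Step 4
Reactants: 8 methyl (2Z,6Z)-8-acetoxy-2-(2,2-dimethoxyethyl)-6-methylocta-2,6-dienoate
Product: 10 (2Z,6Z)-6-(5-methoxyoxolan-3-ylidene)-3-methylhex-2-en-1-ol, via diol dimethyl acetal 9 (not isolated)
Conditions: iBu2AlH (5 equiv), CH2Cl2, −78 to 0 °C; aq. KNaC4H4O6 work-up; then PPTS (5 mol %), CH2Cl2, 0 °C
Reagents that add atoms: none
Why: 1,2-Reduction of the enoate and reductive cleavage of the acetate give a diol whose C14 hydroxyl closes onto the C8 dimethyl acetal by acid-catalysed transacetalisation (five-membered ring), leaving only the C6 allylic alcohol free; PPTS at 0 °C is mild enough to avoid elimination to the furan.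

Step 5
Reactants: 10 (2Z,6Z)-6-(5-methoxyoxolan-3-ylidene)-3-methylhex-2-en-1-ol
Product: 11 (2Z,6Z)-6-(5-methoxyoxolan-3-ylidene)-3-methylhex-2-enal
Conditions: TEMPO (10 mol %), PhI(OAc)2 (1.1 equiv), MeCN/pH 7 buffer, 0 °C
Reagents that add atoms: none
Why: Oxoammonium (TEMPO/PhI(OAc)2) oxidation of a primary allylic alcohol runs near neutral pH and, as for nerol to neral, does not isomerise the Z-enal.

Step 6
Reactants: 11 (2Z,6Z)-6-(5-methoxyoxolan-3-ylidene)-3-methylhex-2-enal; 12 methyl propiolate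
Product: 13 methyl (4R,5Z,9Z)-4-hydroxy-9-(5-methoxyoxolan-3-ylidene)-6-methylnon-5-en-2-ynoate
Conditions: Me2Zn (3 equiv), (S,S)-ProPhenol (10 mol %), Ph3P=O (20 mol %), toluene, 4 °C
Reagents that add atoms: none
Why: Zinc–ProPhenol-catalysed asymmetric alkynylation (Trost); the dinuclear zinc complex binds the enal and the alkynylzinc and delivers the propiolate to one enantioface, setting C6 (4R here).

Step 7
Reactants: 13 methyl (4R,5Z,9Z)-4-hydroxy-9-(5-methoxyoxolan-3-ylidene)-6-methylnon-5-en-2-ynoate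
Product: 15 (5S)-5-[(1Z,5Z)-5-(5-methoxyoxolan-3-ylidene)-2-methylpent-1-en-1-yl]furan-2(5H)-one, via hydroxy Z-enoate 14 (not isolated)
Conditions: H2 (1 atm), Pd/CaCO3 poisoned with Pb(OAc)2, quinoline, EtOAc, rt; lactonisation completed on silica gel
Reagents that add atoms: none
Why: Lindlar cis-semihydrogenation gives the Z-γ-hydroxy enoate, which lactonises to the butenolide with retention at C6 (the descriptor changes to S by priority only); the poisoned catalyst leaves the trisubstituted olefins alone.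

Step 8
Reactants: 15 (5S)-5-[(1Z,5Z)-5-(5-methoxyoxolan-3-ylidene)-2-methylpent-1-en-1-yl]furan-2(5H)-one
Product: 16 (5S)-5-[(1Z,5Z)-5-(5-hydroxyoxolan-3-ylidene)-2-methylpent-1-en-1-yl]furan-2(5H)-one
Conditions: AcOH/THF/H2O (2:2:1), rt
Reagents that add atoms: water, O
Why: Acid-catalysed acetal hydrolysis through the oxocarbenium ion, which water traps to give the lactol (a masked C8 aldehyde protected against conjugation by the C14 oxygen).

Step 9
Reactants: 16 (5S)-5-[(1Z,5Z)-5-(5-hydroxyoxolan-3-ylidene)-2-methylpent-1-en-1-yl]furan-2(5H)-one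
Product: 18 (6R,7R,8R)-8,14-dihydroxygermacra-1(10)Z,4Z-dien-6,12-olide, via hydroxy aldehyde 17 (not isolated)
Conditions: SmI2 (3 equiv, 0.1 M in THF), t-BuOH (3 equiv), THF, 2 mM, 16 added over 8 h, −20 °C to rt
Reagents that add atoms: none
Why: Proposed new method: SmI2 reduces the small equilibrium amount of aldehyde 17 to a ketyl radical anion (C8 with reversed polarity) that adds 10-exo to the β-carbon C7 of the butenolide, after which the α-radical is reduced to a samarium enolate and protonated by t-BuOH; the closest known reactions are SmI2 ketyl–enoate cyclisations to five- to eight-membered rings (including onto unsaturated lactones) and intermolecular SmI2 aldehyde/enoate couplings to γ-lactones; C7 is set by attack anti to the C6–C5 bond (trans-lactone, as in additions to 5-substituted butenolides), and C8 is expected as 8R from an arrangement in which trivalent samarium bridges the ketyl oxygen and the lactone carbonyl while C9 lies anti to C11 as the forming ring requires.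

Step 10
Reactants: 18 (6R,7R,8R)-8,14-dihydroxygermacra-1(10)Z,4Z-dien-6,12-olide
Product: 21 (6R,7R,8R)-8,14-dihydroxygermacra-1(10)Z,4Z,11(13)-trien-6,12-olide, via Mannich base 19 (not isolated), via trimethylammonium iodide 20 (not isolated)
Conditions: LiN(iPr)2 (3.3 equiv), THF, −78 °C; CH2=NMe2+ I− (4 equiv), −78 to 0 °C; then MeI, MeOH, rt; then NaHCO3 (aq.)/CH2Cl2
Reagents that add atoms: Eschenmoser's salt (N,N-dimethylmethyleneiminium iodide), C=[N+](C)C.[I-]
Why: α-Methylenation by Mannich reaction of the lactone lithium enolate with Eschenmoser's salt, N-methylation and E1cB elimination of trimethylamine; no stereocentre is made and C7 is not acidic.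

Step 11
Reactants: 21 (6R,7R,8R)-8,14-dihydroxygermacra-1(10)Z,4Z,11(13)-trien-6,12-olide
Product: 22 (1R,6R,7R,8R,10S)-1,10-epoxy-8,14-dihydroxygermacra-4Z,11(13)-dien-6,12-olide
Conditions: Ti(OiPr)4 (20 mol %), L-(+)-diethyl tartrate (24 mol %), t-BuOOH (2 equiv), 4 Å molecular sieves, CH2Cl2, −20 °C
Reagents that add atoms: tert-butyl hydroperoxide, CC(C)(C)OO
Why: Sharpless asymmetric epoxidation; the titanium tartrate binds the C14 allylic alcohol and L-(+)-tartrate delivers oxygen to the face that gives (1R,10S), which is expected to be the exposed outer face of the trans ring olefin as well, while the electron-poor methylene lactone and the non-allylic C4=C5 olefin do not react.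

Step 12
Reactants: 22 (1R,6R,7R,8R,10S)-1,10-epoxy-8,14-dihydroxygermacra-4Z,11(13)-dien-6,12-olide
Product: 23 (1R,6R,7R,8R,10S)-14-acetoxy-1,10-epoxy-8-hydroxygermacra-4Z,11(13)-dien-6,12-olide
Conditions: Ac2O (1.1 equiv), 2,4,6-collidine, CH2Cl2, −20 °C
Reagents that add atoms: acetic anhydride, CC(=O)OC(C)=O
Why: Kinetically selective acylation of the primary C14 alcohol over the hindered secondary C8 alcohol; the weak base avoids Payne rearrangement of the epoxy alcohol.

Step 13
Reactants: 24 angelic acid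
Product: 25 (2Z)-2-methylbut-2-en-1-ol
Conditions: LiAlH4, Et2O, 0 °C
Reagents that add atoms: none
Why: Hydride 1,2-reduction of the carboxylic acid at 0 °C keeps the Z geometry that later fixes the trans relation of the two oxirane methyl groups.

Step 14
Reactants: 25 (2Z)-2-methylbut-2-en-1-ol
Product: 26 [(2S,3R)-2,3-dimethyloxiran-2-yl]methanol
Conditions: Ti(OiPr)4 (10 mol %), L-(+)-diethyl tartrate (12 mol %), t-BuOOH, 4 Å molecular sieves, CH2Cl2, −20 °C
Reagents that add atoms: tert-butyl hydroperoxide, CC(C)(C)OO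
Why: Sharpless asymmetric epoxidation; L-(+)-tartrate selects the olefin face that gives the (2S,3R)-epoxy alcohol, and syn oxygen transfer to the Z olefin sets both centres together.

Step 15
Reactants: 26 [(2S,3R)-2,3-dimethyloxiran-2-yl]methanol
Product: 27 (2R,3R)-2,3-dimethyloxirane-2-carboxylic acid
Conditions: RuCl3 (2 mol %), NaIO4 (3 equiv), MeCN/EtOAc/H2O, 0 °C to rt
Reagents that add atoms: water, O
Why: RuO4-catalysed (RuCl3/NaIO4) oxidation of the primary alcohol to the acid leaves the trisubstituted oxirane untouched; C2 changes from S to R only through the priority change.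

Step 16
Reactants: 23 (1R,6R,7R,8R,10S)-14-acetoxy-1,10-epoxy-8-hydroxygermacra-4Z,11(13)-dien-6,12-olide; 27 (2R,3R)-2,3-dimethyloxirane-2-carboxylic acid
Product: 29 (1R,6R,7R,8R,10S)-14-acetoxy-1,10-epoxy-8-[(2R,3R)-2,3-dimethyloxirane-2-carbonyloxy]germacra-4Z,11(13)-dien-6,12-olide, via mixed anhydride 28 (not isolated)
Conditions: 27, 2,4,6-trichlorobenzoyl chloride, Et3N, THF, rt; then 23, DMAP, toluene, rt
Reagents that add atoms: none
Why: Yamaguchi esterification through the mixed anhydride and DMAP acyl transfer acylates the hindered 8-hydroxyl with retention at C8 and without opening either oxirane.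

## Compound list

1 | neryl acetate, (2Z)-3,7-dimethylocta-2,6-dien-1-yl acetate | CC(=O)OC/C=C(/C)CCC=C(C)C | starting material
2 | ozonide, (2Z)-5-(5,5-dimethyl-1,2,4-trioxolan-3-yl)-3-methylpent-2-en-1-yl acetate | CC(=O)OC/C=C(/C)CCC1OOC(C)(C)O1 | intermediate
3 | (2Z)-3-methyl-6-oxohex-2-en-1-yl acetate | CC(=O)OC/C=C(/C)CCC=O | intermediate
4 | methyl 2-[bis(2,2,2-trifluoroethoxy)phosphoryl]acetate | COC(=O)CP(=O)(OCC(F)(F)F)OCC(F)(F)F | starting material
5 | 2,2-dimethoxyethanol | COC(OC)CO | starting material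
6 | 2,2-dimethoxyethyl trifluoromethanesulfonate | COC(OC)COS(=O)(=O)C(F)(F)F | intermediate
7 | methyl 2-[bis(2,2,2-trifluoroethoxy)phosphoryl]-4,4-dimethoxybutanoate (racemic) | COC(=O)C(CC(OC)OC)P(=O)(OCC(F)(F)F)OCC(F)(F)F | intermediate
8 | methyl (2Z,6Z)-8-acetoxy-2-(2,2-dimethoxyethyl)-6-methylocta-2,6-dienoate | CC(=O)OC/C=C(/C)CC/C=C(/CC(OC)OC)C(=O)OC | intermediate
9 | (2Z,6Z)-2-(2,2-dimethoxyethyl)-6-methylocta-2,6-diene-1,8-diol | OC/C=C(/C)CC/C=C(/CC(OC)OC)CO | intermediate
10 | (2Z,6Z)-6-(5-methoxyoxolan-3-ylidene)-3-methylhex-2-en-1-ol | OC/C=C(/C)CC/C=C1/CC(OC)OC1 | intermediate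
11 | (2Z,6Z)-6-(5-methoxyoxolan-3-ylidene)-3-methylhex-2-enal | O=C/C=C(/C)CC/C=C1/CC(OC)OC1 | intermediate
12 | methyl propiolate | C#CC(=O)OC | starting material
13 | methyl (4R,5Z,9Z)-4-hydroxy-9-(5-methoxyoxolan-3-ylidene)-6-methylnon-5-en-2-ynoate | COC(=O)C#C[C@H](O)/C=C(/C)CC/C=C1/CC(OC)OC1 | intermediate
14 | methyl (2Z,4S,5Z,9Z)-4-hydroxy-9-(5-methoxyoxolan-3-ylidene)-6-methylnona-2,5-dienoate | COC(=O)/C=C\[C@H](O)/C=C(/C)CC/C=C1/CC(OC)OC1 | intermediate
15 | (5S)-5-[(1Z,5Z)-5-(5-methoxyoxolan-3-ylidene)-2-methylpent-1-en-1-yl]furan-2(5H)-one | O=C1O[C@@H](C=C1)/C=C(/C)CC/C=C2/CC(OC)OC2 | intermediate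
16 | (5S)-5-[(1Z,5Z)-5-(5-hydroxyoxolan-3-ylidene)-2-methylpent-1-en-1-yl]furan-2(5H)-one | O=C1O[C@@H](C=C1)/C=C(/C)CC/C=C2/CC(O)OC2 | intermediate
17 | (3Z,7Z)-3-(hydroxymethyl)-7-methyl-8-[(2S)-5-oxo-2,5-dihydrofuran-2-yl]octa-3,7-dienal | O=C1O[C@@H](C=C1)/C=C(/C)CC/C=C(\CO)CC=O | intermediate
18 | (6R,7R,8R)-8,14-dihydroxygermacra-1(10)Z,4Z-dien-6,12-olide | C1C(=O)O[C@@H]2/C=C(/C)CC/C=C(\CO)C[C@@H](O)[C@@H]12 | intermediate
19 | (6R,7R,8R)-13-(dimethylamino)-8,14-dihydroxygermacra-1(10)Z,4Z-dien-6,12-olide (C11 epimers) | CN(C)CC1C(=O)O[C@@H]2/C=C(/C)CC/C=C(\CO)C[C@@H](O)[C@@H]12 | intermediate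
20 | N-methyl ammonium iodide of 19 (13-trimethylammonio lactone iodide) | C[N+](C)(C)CC1C(=O)O[C@@H]2/C=C(/C)CC/C=C(\CO)C[C@@H](O)[C@@H]12.[I-] | intermediate
21 | (6R,7R,8R)-8,14-dihydroxygermacra-1(10)Z,4Z,11(13)-trien-6,12-olide | C=C1C(=O)O[C@@H]2/C=C(/C)CC/C=C(\CO)C[C@@H](O)[C@@H]12 | intermediate
22 | (1R,6R,7R,8R,10S)-1,10-epoxy-8,14-dihydroxygermacra-4Z,11(13)-dien-6,12-olide | C=C1C(=O)O[C@@H]2/C=C(/C)CC[C@H]3O[C@]3(CO)C[C@@H](O)[C@@H]12 | intermediate
23 | (1R,6R,7R,8R,10S)-14-acetoxy-1,10-epoxy-8-hydroxygermacra-4Z,11(13)-dien-6,12-olide | C=C1C(=O)O[C@@H]2/C=C(/C)CC[C@H]3O[C@]3(COC(C)=O)C[C@@H](O)[C@@H]12 | intermediate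
24 | angelic acid, (2Z)-2-methylbut-2-enoic acid | C/C=C(/C)C(O)=O | starting material
25 | angelyl alcohol, (2Z)-2-methylbut-2-en-1-ol | C/C=C(/C)CO | intermediate
26 | [(2S,3R)-2,3-dimethyloxiran-2-yl]methanol | OC[C@]1(C)O[C@@H]1C | intermediate
27 | (2R,3R)-2,3-dimethyloxirane-2-carboxylic acid | OC(=O)[C@]1(C)O[C@@H]1C | intermediate
28 | (2R,3R)-2,3-dimethyloxirane-2-carboxylic 2,4,6-trichlorobenzoic anhydride | O=C(OC(=O)[C@]1(C)O[C@@H]1C)c1c(Cl)cc(Cl)cc1Cl | intermediate
29 | (1R,6R,7R,8R,10S)-14-acetoxy-1,10-epoxy-8-[(2R,3R)-2,3-dimethyloxirane-2-carbonyloxy]germacra-4Z,11(13)-dien-6,12-olide (CNP0232260.3) | C=C1C(=O)O[C@@H]2/C=C(/C)CC[C@H]3O[C@]3(COC(C)=O)C[C@@H](OC(=O)[C@]3(C)O[C@@H]3C)[C@@H]12 | target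

## Step count and risks

Total steps: 16 (steps 1–16). Longest linear sequence: 12 (steps 1, 3–12, 16, from neryl acetate). Side branches: step 2 (phosphonate) and steps 13–15 (epoxy acid).

The three steps most likely to fail:

Step 9 (ketyl ring closure). The ten-membered ring may not close, and the C8 configuration is the least predictable outcome of the route. Fallback: a polar acyl-anion ring closure followed by a reagent-controlled reduction. Setting out from lactol 16, a thiazolium carbene (3-benzyl-5-(2-hydroxyethyl)-4-methylthiazolium chloride, Et3N, dioxane, 60 °C, 5 mM) turns the open aldehyde into a Breslow intermediate. This adds intramolecularly to C7 (Stetter reaction) and gives the ketone (6R,7S)-14-hydroxy-8-oxogermacra-1(10)Z,4Z-dien-6,12-olide F1. Reduction with (S)-Me-CBS oxazaborolidine and catecholborane (toluene, −78 °C) then sets 8R by reagent control, and the sequence comes back to the route at 18.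

Step 11 (epoxidation of the macrocycle). The tartrate-preferred face may be mismatched with the ring conformation, and the titanium Lewis acid may trigger transannular opening of the new oxirane. Fallback: substrate-controlled epoxidation as the last step. Setting out from 21, selective acetylation (Ac2O, 2,4,6-collidine, −20 °C) gives (6R,7R,8R)-14-acetoxy-8-hydroxygermacra-1(10)Z,4Z,11(13)-trien-6,12-olide F2. Yamaguchi esterification with 27 gives (6R,7R,8R)-14-acetoxy-8-[(2R,3R)-2,3-dimethyloxirane-2-carbonyloxy]germacra-1(10)Z,4Z,11(13)-trien-6,12-olide F3. Buffered m-CPBA (NaHCO3, CH2Cl2, 0 °C) then epoxidises the strained trans ring olefin from its outer face, and the sequence comes back to the route at 29.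

Step 6 (asymmetric alkynylation of a Z-β,β-disubstituted enal). The enantioselectivity may be low or the enal may isomerise to E. Fallback: racemic addition, oxidation and asymmetric ynone reduction. Setting out from 11, lithium methyl propiolate (12, LiN(SiMe3)2, THF, −78 °C) gives racemic methyl (5Z,9Z)-4-hydroxy-9-(5-methoxyoxolan-3-ylidene)-6-methylnon-5-en-2-ynoate F4. MnO2 (CH2Cl2, rt) gives the ynone methyl (5Z,9Z)-9-(5-methoxyoxolan-3-ylidene)-6-methyl-4-oxonon-5-en-2-ynoate F5. Midland reduction with (R)-Alpine-Borane (THF, rt) then gives the (4R)-alcohol, and the sequence comes back to the route at 13.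

Further compounds

F1 | step 9 | (6R,7S)-14-hydroxy-8-oxogermacra-1(10)Z,4Z-dien-6,12-olide | C1C(=O)O[C@@H]2/C=C(/C)CC/C=C(\CO)CC(=O)[C@@H]12
F2 | step 11 | (6R,7R,8R)-14-acetoxy-8-hydroxygermacra-1(10)Z,4Z,11(13)-trien-6,12-olide | C=C1C(=O)O[C@@H]2/C=C(/C)CC/C=C(\COC(C)=O)C[C@@H](O)[C@@H]12
F3 | step 11 | (6R,7R,8R)-14-acetoxy-8-[(2R,3R)-2,3-dimethyloxirane-2-carbonyloxy]germacra-1(10)Z,4Z,11(13)-trien-6,12-olide | C=C1C(=O)O[C@@H]2/C=C(/C)CC/C=C(\COC(C)=O)C[C@@H](OC(=O)[C@]3(C)O[C@@H]3C)[C@@H]12
F4 | step 6 | racemic methyl (5Z,9Z)-4-hydroxy-9-(5-methoxyoxolan-3-ylidene)-6-methylnon-5-en-2-ynoate | COC(=O)C#CC(O)/C=C(/C)CC/C=C1/CC(OC)OC1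
F5 | step 6 | methyl (5Z,9Z)-9-(5-methoxyoxolan-3-ylidene)-6-methyl-4-oxonon-5-en-2-ynoate | COC(=O)C#CC(=O)/C=C(/C)CC/C=C1/CC(OC)OC1
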